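**Plan**

1. Numbering used throughout (isochromene): C1 (the CH between the ring oxygen O2 and C8a), C3 (carries the side chain), C4, C4a, C5, C6 (C=O), C7 (quaternary), C8 (C=O), C8a.
2. Retrosynthesis: the enal comes from the allylic alcohol and the phenols from silyl ethers; the pyran ring is cut at C1–C8a, then O2–C1/O2–C3 (formic acid plus an alkyne); C4a–C4 is cut to an acetylide plus a para-quinol ester dienone; C7–O is cut to a phenol plus protected orsellinic acid.
3. Forward: the carbocycle comes from 3,5-dimethoxy-4-methylphenol, dearomatised with the orsellinate entering as an O-nucleophile; acetylide addition and hydrolysis give a 5-alkynyl vinylogous acid; formic acid is added across the alkyne; the pyran ring is closed last.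
4. Enabling feature: in the 2-aroyloxy-2-methylcyclohex-4-ene-1,3-dione precursor a mirror plane runs through C7 and C4a, so C5 and C8a are enantiotopic and exchange by tautomerism. A formyl carbon tethered through O2 can bond to only one of them, and that choice alone fixes C7.
5. Stereochemistry: the single stereocentre (C7, R) is set in the ring closure by a chiral Brønsted acid (desymmetrisation); every earlier intermediate is achiral or rapidly racemising.

Key step: step 7

Assumption: the sense of induction of the chiral acid in step 7 cannot be predicted with certainty; the route is written for whichever enantiomer of the acid favours the (R)-product.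

**Step 1**
Reactants: 1 2,6-dimethoxytoluene
Product: 3 3,5-dimethoxy-4-methylphenol, via arylboronate 2 (not isolated)
Conditions: [Ir(OMe)(cod)]2 (1.5 mol %), 4,4′-di-tert-butyl-2,2′-bipyridine, B2pin2, hexane, 80 °C; then H2O2 (30 %), NaOH aq, THF, 0 °C
Reagents that add atoms: hydrogen peroxide, OO
Why: Iridium-catalysed C–H borylation is sterically directed to the one ring position with no ortho substituent (para to the methyl group), and oxidation of the boronate should give the phenol (one-pot borylation/oxidation).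

**Step 2**
Reactants: 4 orsellinic acid
Product: 6 2,4-bis(triisopropylsilyloxy)-6-methylbenzoic acid, via silyl ester 5 (not isolated)
Conditions: TIPSCl (3.5 equiv), imidazole, DMF, 40 °C; then AcOH/THF/H2O, rt
Reagents that add atoms: triisopropylsilyl chloride, CC(C)[Si](Cl)(C(C)C)C(C)C
Why: Exhaustive silylation followed by selective hydrolysis of the much more labile silyl ester should leave both phenols as acid-stable aryl silyl ethers and the carboxylic acid free.

**Step 3**
Reactants: 7 (E)-pent-2-en-4-yn-1-ol
Product: 8 (E)-tert-butyl(pent-2-en-4-yn-1-yloxy)diphenylsilane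
Conditions: TBDPSCl, imidazole, CH2Cl2, 0 °C → rt
Reagents that add atoms: tert-butyldiphenylsilyl chloride, CC(C)(C)[Si](Cl)(c1ccccc1)c1ccccc1
Why: Routine silylation of a primary alcohol; the TBDPS ether is chosen because it should survive the aqueous acid of step 5, and the alcohol oxidation level is kept so that the alkyne stays polarised by the ring alone until step 6.

**Step 4**
Reactants: 3 3,5-dimethoxy-4-methylphenol; 6 2,4-bis(triisopropylsilyloxy)-6-methylbenzoic acid
Product: 10 para-quinol ester dienone, via bis(aroyloxy)iodobenzene 9 (not isolated)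
Conditions: PhI(OAc)2 (1.05 equiv), 6 (2.1 equiv), PhCl, 45 °C, reduced pressure (AcOH removed); then 3, CH2Cl2/(CF3)2CHOH, −20 → 0 °C
Reagents that add atoms: none
Why: Ligand exchange gives 9, which oxidises the phenol so that the carboxylate oxygen is captured at the para carbon (methyl-bearing, activated by both methoxy groups) in a Wessely-type oxidative dearomatising acyloxylation; the hindered tertiary ester is thus made by O-alkylation of the carboxylate instead of by acylating a tertiary alcohol, and the product is achiral.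

**Step 5**
Reactants: 10 para-quinol ester dienone; 8 (E)-tert-butyl(pent-2-en-4-yn-1-yloxy)diphenylsilane
Product: 14 5-alkynyl vinylogous acid, via lithium acetylide 11 (not isolated), via tertiary carbinol 12 (not isolated), via methoxy dienone 13 (not isolated)
Conditions: 8 (1.2 equiv), n-BuLi, THF, −78 °C; 10, −78 → −20 °C; then 2 M HCl, THF, 0 °C → rt
Reagents that add atoms: water, O
Why: 1,2-Addition of the acetylide to the doubly vinylogous ester carbonyl, then acid ionisation of the bis-allylic carbinol and hydrolysis of both enol ethers (Stork–Danheiser transposition) should give the vinylogous acid; the di-ortho-substituted aryl ester is too hindered to be attacked, and the product is a fast-tautomerising, effectively achiral species.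

**Step 6**
Reactants: 14 5-alkynyl vinylogous acid
Product: 15 (Z)-enol formate
Conditions: Ph3PAuNTf2 (5 mol %), HCO2H (3 equiv), toluene, 0 °C → rt; rapid filtration through neutral silica
Reagents that add atoms: formic acid, OC=O
Why: Gold-catalysed anti hydro-acyloxylation of an alkyne: the triple bond is polarised by the electron-poor ring carbon C4a and by the vinyl group on C3, so the formate oxygen should add at C3 and protodeauration should place H on C4 trans to it, giving O2 cis to the ring (Z), the geometry the ring closure needs.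

**Step 7**
Reactants: 15 (Z)-enol formate
Product: 17 (R)-silyl-protected azaphilone, via lactol 16 (not isolated)
Conditions: 3,3′-bis(2,4,6-triisopropylphenyl)-1,1′-binaphthyl-2,2′-diyl N-triflylphosphoramide (10 mol %) of the handedness that delivers (R)-17, 5 Å molecular sieves, toluene, −40 → 0 °C
Reagents that add atoms: none
Why: Proposed new method: the acid should hold 15 at two points (acidic N–H on the formyl oxygen, P=O on the enol O–H next to C7), so that the enol carbon adds to the tethered formyl carbon C1 to give lactol 16, which loses water to the C1=C8a enol ether of 17. The closest known reaction types are the Kostanecki–Robinson cyclocondensation of O-acylated enols (C–C closure onto an ester carbonyl, then dehydration), chiral-acid-catalysed additions of enols to activated carbonyl groups, and the Hajos–Parrish desymmetrisation of 2,2-disubstituted cyclic 1,3-diketones. The pyran ring closes in a 6-(enolexo)-exo-trig mode, the C8=C8a enol bond and the formyl C=O both lying outside the new ring. C1 and C8a end up sp2, so the only stereocentre at stake is C7: it becomes stereogenic when the enantiotopic enol carbons C8a and C5 of the mirror-symmetric, tautomerising vinylogous acid are told apart, and the catalyst, whose pocket contains the C7 methyl and aroyloxy groups because it is hydrogen-bonded to the neighbouring enol hydroxyl, is the controlling element. The selectivity needed is enantiotopic-site selectivity (C8a against C5) and not constitutional selectivity, since the (Z)-enol formate tether reaches only these two carbons, both closures give the same skeleton, and fast keto–enol exchange lets all material drain through the favoured arm. Once C8a bears C1 the exchange is blocked and the configuration at C7 is fixed.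

**Step 8**
Reactants: 17 (R)-silyl-protected azaphilone
Product: 18 (R)-allylic alcohol with free phenols
Conditions: HF·pyridine, pyridine, THF, 0 °C → rt
Reagents that add atoms: none
Why: Fluoride cleavage of the two aryl triisopropylsilyl ethers and the primary TBDPS ether under buffered acidic conditions that the azaphilone core and the tertiary ester should tolerate; C7 is not touched.

**Step 9**
Reactants: 18 (R)-allylic alcohol with free phenols
Product: 19 target aldehyde
Conditions: MnO2 (activated, excess), CH2Cl2, rt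
Reagents that add atoms: none
Why: Activated MnO2 should oxidise the allylic primary alcohol selectively to the (E)-enal without affecting the hydrogen-bonded phenols, the ester or the stereocentre.

**Compound list**

1 | 2,6-dimethoxytoluene | Cc1c(OC)cccc1OC | starting material
2 | 2-(3,5-dimethoxy-4-methylphenyl)-4,4,5,5-tetramethyl-1,3,2-dioxaborolane | Cc1c(OC)cc(B2OC(C)(C)C(C)(C)O2)cc1OC | intermediate
3 | 3,5-dimethoxy-4-methylphenol | Cc1c(OC)cc(O)cc1OC | intermediate
4 | orsellinic acid (2,4-dihydroxy-6-methylbenzoic acid) | Cc1cc(O)cc(O)c1C(=O)O | starting material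
5 | triisopropylsilyl 2,4-bis(triisopropylsilyloxy)-6-methylbenzoate | Cc1cc(O[Si](C(C)C)(C(C)C)C(C)C)cc(O[Si](C(C)C)(C(C)C)C(C)C)c1C(=O)O[Si](C(C)C)(C(C)C)C(C)C | intermediate
6 | 2,4-bis(triisopropylsilyloxy)-6-methylbenzoic acid | Cc1cc(O[Si](C(C)C)(C(C)C)C(C)C)cc(O[Si](C(C)C)(C(C)C)C(C)C)c1C(=O)O | intermediate
7 | (E)-pent-2-en-4-yn-1-ol | C#C/C=C/CO | starting material
8 | (E)-tert-butyl(pent-2-en-4-yn-1-yloxy)diphenylsilane | C#C/C=C/CO[Si](c1ccccc1)(c1ccccc1)C(C)(C)C | intermediate
9 | bis[2,4-bis(triisopropylsilyloxy)-6-methylbenzoyloxy]iodobenzene | Cc1cc(O[Si](C(C)C)(C(C)C)C(C)C)cc(O[Si](C(C)C)(C(C)C)C(C)C)c1C(=O)OI(OC(=O)c1c(C)cc(O[Si](C(C)C)(C(C)C)C(C)C)cc1O[Si](C(C)C)(C(C)C)C(C)C)c1ccccc1 | intermediate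
10 | 2,6-dimethoxy-1-methyl-4-oxocyclohexa-2,5-dien-1-yl 2,4-bis(triisopropylsilyloxy)-6-methylbenzoate (achiral para-quinol ester) | COC1=CC(=O)C=C(OC)C1(C)OC(=O)c1c(C)cc(O[Si](C(C)C)(C(C)C)C(C)C)cc1O[Si](C(C)C)(C(C)C)C(C)C | intermediate
11 | lithium acetylide of 8 | [Li]C#C/C=C/CO[Si](c1ccccc1)(c1ccccc1)C(C)(C)C | intermediate
12 | 4-hydroxy-2,6-dimethoxy-1-methyl-4-[(E)-5-(tert-butyldiphenylsilyloxy)pent-3-en-1-ynyl]cyclohexa-2,5-dien-1-yl 2,4-bis(triisopropylsilyloxy)-6-methylbenzoate (achiral cis/trans carbinols) | COC1=CC(O)(C#C/C=C/CO[Si](c2ccccc2)(c2ccccc2)C(C)(C)C)C=C(OC)C1(C)OC(=O)c1c(C)cc(O[Si](C(C)C)(C(C)C)C(C)C)cc1O[Si](C(C)C)(C(C)C)C(C)C | intermediate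
13 | racemic 6-methoxy-1-methyl-2-oxo-4-[(E)-5-(tert-butyldiphenylsilyloxy)pent-3-en-1-ynyl]cyclohexa-3,5-dien-1-yl 2,4-bis(triisopropylsilyloxy)-6-methylbenzoate | COC1=CC(C#C/C=C/CO[Si](c2ccccc2)(c2ccccc2)C(C)(C)C)=CC(=O)C1(C)OC(=O)c1c(C)cc(O[Si](C(C)C)(C(C)C)C(C)C)cc1O[Si](C(C)C)(C(C)C)C(C)C | intermediate
14 | 6-hydroxy-1-methyl-2-oxo-4-[(E)-5-(tert-butyldiphenylsilyloxy)pent-3-en-1-ynyl]cyclohexa-3,5-dien-1-yl 2,4-bis(triisopropylsilyloxy)-6-methylbenzoate (enol form of the 2-aroyloxy-2-methyl-5-alkynylcyclohex-4-ene-1,3-dione; the two enol forms are mirror images in fast exchange, so no configuration is given) | OC1=CC(C#C/C=C/CO[Si](c2ccccc2)(c2ccccc2)C(C)(C)C)=CC(=O)C1(C)OC(=O)c1c(C)cc(O[Si](C(C)C)(C(C)C)C(C)C)cc1O[Si](C(C)C)(C(C)C)C(C)C | intermediate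
15 | 4-[(1Z,3E)-2-formyloxy-5-(tert-butyldiphenylsilyloxy)penta-1,3-dienyl]-6-hydroxy-1-methyl-2-oxocyclohexa-3,5-dien-1-yl 2,4-bis(triisopropylsilyloxy)-6-methylbenzoate (same exchange as 14) | OC1=CC(/C=C(OC=O)/C=C/CO[Si](c2ccccc2)(c2ccccc2)C(C)(C)C)=CC(=O)C1(C)OC(=O)c1c(C)cc(O[Si](C(C)C)(C(C)C)C(C)C)cc1O[Si](C(C)C)(C(C)C)C(C)C | intermediate
16 | 1,8-dihydroxy-7-methyl-6-oxo-3-[(E)-3-(tert-butyldiphenylsilyloxy)prop-1-enyl]-6,7-dihydro-1H-isochromen-7-yl 2,4-bis(triisopropylsilyloxy)-6-methylbenzoate (lactol; C7 arranged as in 17, C1 unassigned) | Cc1cc(O[Si](C(C)C)(C(C)C)C(C)C)cc(O[Si](C(C)C)(C(C)C)C(C)C)c1C(=O)O[C@]1(C)C(=O)C=C2C=C(/C=C/CO[Si](c3ccccc3)(c3ccccc3)C(C)(C)C)OC(O)C2=C1O | intermediate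
17 | (7R)-7-methyl-6,8-dioxo-3-[(E)-3-(tert-butyldiphenylsilyloxy)prop-1-enyl]-7,8-dihydro-6H-isochromen-7-yl 2,4-bis(triisopropylsilyloxy)-6-methylbenzoate | Cc1cc(O[Si](C(C)C)(C(C)C)C(C)C)cc(O[Si](C(C)C)(C(C)C)C(C)C)c1C(=O)O[C@]1(C)C(=O)C=C2C=C(/C=C/CO[Si](c3ccccc3)(c3ccccc3)C(C)(C)C)OC=C2C1=O | intermediate
18 | (7R)-3-[(E)-3-hydroxyprop-1-enyl]-7-methyl-6,8-dioxo-7,8-dihydro-6H-isochromen-7-yl 2,4-dihydroxy-6-methylbenzoate | Cc1cc(O)cc(O)c1C(=O)O[C@]1(C)C(=O)C=C2C=C(/C=C/CO)OC=C2C1=O | intermediate
19 | (7R)-7-methyl-6,8-dioxo-3-[(E)-3-oxoprop-1-enyl]-7,8-dihydro-6H-isochromen-7-yl 2,4-dihydroxy-6-methylbenzoate | Cc1cc(O)cc(O)c1C(=O)O[C@]1(C)C(=O)C=C2C=C(/C=C/C=O)OC=C2C1=O | target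

**Step count**

Total steps: 9. Longest linear sequence: 7 steps (1 → 3 → 10 → 14 → 15 → 17 → 18 → 19; steps 1, 4, 5, 6, 7, 8, 9).

**Steps most likely to fail**

Step 7 (Proposed new method). The catalyst may discriminate poorly between the two enantiotopic enol carbons, or the closure may run through an uncatalysed background path, either of which would erode the enantiomeric purity. Fallback with known chemistry, leaving the route at 14 and rejoining at 17: gold-catalysed hydration of the alkyne of 14 (Ph3PAuNTf2, wet dioxane) should give the side-chain ketone F1. Heating F1 with triethyl orthoformate and catalytic TsOH in toluene formylates an enol carbon first and closes the pyran through O2–C1, the classical order for pyranone-type rings, giving the racemic silyl-protected azaphilone F2. Preparative chromatography of F2 on a chiral stationary phase then delivers the (R)-enantiomer, which is 17.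

Step 6. The enol formate may close the ring prematurely and without the chiral catalyst in the acidic medium, or the alkyne may be hydrated by adventitious water. Fallback, leaving the route at 14 and rejoining at 15: the enolic nucleophile is masked first. Allyl alcohol with pyridinium p-toluenesulfonate and azeotropic removal of water should convert 14 into the allyl vinylogous ester F3, which has no enol carbon free to attack. The same gold-catalysed formic acid addition then gives its (Z)-enol formate F4. Pd(PPh3)4 with triethylammonium formate removes the allyl group under neutral conditions to release 15, which is taken directly into step 7.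

Step 4. The carboxylate may be captured at an unsubstituted ortho carbon instead of the para carbon, or the very electron-rich phenol may be over-oxidised. Fallback, leaving the route at 3 and rejoining at 10: the oxygen is introduced first and the ester made afterwards. Singlet-oxygen-type para-oxygenation of 3 (KHSO5 as Oxone, NaHCO3, aqueous MeCN) should give the para-hydroperoxide F5, and dimethyl sulfide reduces it to the para-quinol F6. Acid 6 is converted with 1-chloro-N,N,2-trimethylprop-1-en-1-amine into the acid chloride F7, which acylates the lithium alkoxide of F6 (LiN(SiMe3)2, THF, −78 °C) to give 10.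

**Further compounds**

F1 | step 7 | 6-hydroxy-1-methyl-2-oxo-4-[(E)-2-oxo-5-(tert-butyldiphenylsilyloxy)pent-3-enyl]cyclohexa-3,5-dien-1-yl 2,4-bis(triisopropylsilyloxy)-6-methylbenzoate | OC1=CC(CC(=O)/C=C/CO[Si](c2ccccc2)(c2ccccc2)C(C)(C)C)=CC(=O)C1(C)OC(=O)c1c(C)cc(O[Si](C(C)C)(C(C)C)C(C)C)cc1O[Si](C(C)C)(C(C)C)C(C)C
F2 | step 7 | racemic 7-methyl-6,8-dioxo-3-[(E)-3-(tert-butyldiphenylsilyloxy)prop-1-enyl]-7,8-dihydro-6H-isochromen-7-yl 2,4-bis(triisopropylsilyloxy)-6-methylbenzoate | Cc1cc(O[Si](C(C)C)(C(C)C)C(C)C)cc(O[Si](C(C)C)(C(C)C)C(C)C)c1C(=O)OC1(C)C(=O)C=C2C=C(/C=C/CO[Si](c3ccccc3)(c3ccccc3)C(C)(C)C)OC=C2C1=O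
F3 | step 6 | racemic 6-allyloxy-1-methyl-2-oxo-4-[(E)-5-(tert-butyldiphenylsilyloxy)pent-3-en-1-ynyl]cyclohexa-3,5-dien-1-yl 2,4-bis(triisopropylsilyloxy)-6-methylbenzoate | C=CCOC1=CC(C#C/C=C/CO[Si](c2ccccc2)(c2ccccc2)C(C)(C)C)=CC(=O)C1(C)OC(=O)c1c(C)cc(O[Si](C(C)C)(C(C)C)C(C)C)cc1O[Si](C(C)C)(C(C)C)C(C)C
F4 | step 6 | racemic 6-allyloxy-4-[(1Z,3E)-2-formyloxy-5-(tert-butyldiphenylsilyloxy)penta-1,3-dienyl]-1-methyl-2-oxocyclohexa-3,5-dien-1-yl 2,4-bis(triisopropylsilyloxy)-6-methylbenzoate | C=CCOC1=CC(/C=C(OC=O)/C=C/CO[Si](c2ccccc2)(c2ccccc2)C(C)(C)C)=CC(=O)C1(C)OC(=O)c1c(C)cc(O[Si](C(C)C)(C(C)C)C(C)C)cc1O[Si](C(C)C)(C(C)C)C(C)C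
F5 | step 4 | 4-hydroperoxy-3,5-dimethoxy-4-methylcyclohexa-2,5-dien-1-one | COC1=CC(=O)C=C(OC)C1(C)OO
F6 | step 4 | 4-hydroxy-3,5-dimethoxy-4-methylcyclohexa-2,5-dien-1-one | COC1=CC(=O)C=C(OC)C1(C)O
F7 | step 4 | 2,4-bis(triisopropylsilyloxy)-6-methylbenzoyl chloride | Cc1cc(O[Si](C(C)C)(C(C)C)C(C)C)cc(O[Si](C(C)C)(C(C)C)C(C)C)c1C(Cl)=O
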